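- 15.8% of the starting material had gone by 1.50 h in the midnight run, read as open intermediate plus target. Side products went unread, so this sum leaves them out.

- midnight: starting material 0.25 M; coupling partner 0.45 M; free catalyst 0.12 mM; run made earlier
- flask: starting material 0.25 M; coupling partner 0.450 M; free catalyst 0.25 mM; time 2.5 d

midnight run (percent of the starting material charged)

| time / h | open intermediate / % | target / % |
|---|---|---|
| 0.500 | 7.2 | 0.8 |
| 1.50 | 15.8 | 0 |
| 3.00 | 24.2 | 1.1 |
| 4.00 | 27.7 | 2.0 |
| 6.00 | 32.1 | 2.5 |

(each reading ± 1 percentage point)

- a species is counted by the starting material in it: one self-condensation product or side product A counts as two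
- what was read earlier has a scatter of 1 percentage point, one standard deviation
- steps under discussion: starting material + free catalyst -> free catalyst + open intermediate; free catalyst + open intermediate <-> catalyst intermediate; coupling partner + catalyst intermediate -> free catalyst + target; 2 starting material -> self-condensation product; starting material + open intermediate -> side product A; open intermediate -> side product B
- no earlier run changes the charge of free catalyst; that part of a forecast is a guess

- time, not beyond 2.5 d, at which the flask holds most open intermediate
- the amount of open intermediate, in percent of the starting material charged, at that time

- Starting material is the limiting reagent, charged at less than the coupling partner. While the catalyst is taken as free, the balance of starting material is pseudo-first-order, and this reading gives 0.115 h⁻¹ for the midnight run.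
- The bench rule says that the flask, with 2.08 times the catalyst, replays the midnight run that much faster. This scaling is a guess, since no earlier run changes the catalyst.
- So we carry the drain half-life, the time in which the flask's catalyst, taken as free, halves the starting material: 2.90 h.
- The rule has a border. The last midnight reading maps to 2.88 h in the flask, and the 2.5 d allowed is 20.8 times longer. The step from open intermediate to side product B has no catalyst in its equation, so the rule does not cover it.
- We expect the flask's peak by 3 half-lives, 8.71 h, where this reckoning leaves 12.5% of the starting material.
- The forecast gives 54% at 0.75 d, later than our time, reading the slowdown mainly as “catalyst being tied up by open intermediate”.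
- The flask peaks at 0.259 d with 44.6% open intermediate, and 29.3% starting material stands then.

    starting material + free catalyst → free catalyst + open intermediate (k = 0.306 M⁻¹ s⁻¹)
    free catalyst + open intermediate ⇌ catalyst intermediate (K = 6.97 M⁻¹, k = 0.292 M⁻¹ s⁻¹)
    coupling partner + catalyst intermediate → free catalyst + target (k = 0.0299 M⁻¹ s⁻¹)
    2 starting material → self-condensation product (k = 2.30 × 10⁻⁷ M⁻¹ s⁻¹)
    starting material + open intermediate → side product A (k = 1.16 × 10⁻⁵ M⁻¹ s⁻¹)
    open intermediate → side product B (k = 2.00 × 10⁻⁵ s⁻¹)

- The flask's peak lies 2.14 drain half-lives in, where the half-life reckons 22.6% starting material. For the neighbouring flask with 1.5 × 10⁻⁴ M of free catalyst, the half-life stretches to 4.84 h, which reckons 0.0185% left at 2.5 d; that flask holds 0.0217% of its starting material.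

The earlier runs and the new flask were computed on assumed constants, noise included.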